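**Plan**

- Target 23 is a gallocatechin unit (unit 1, 2R,3S) joined through its 4'-oxygen to C7 of an epigallocatechin unit (unit 2, 2R,3R). Flavan numbering (O1, C2, C3, C4, C4a to C8a, primed ring B) is used for each unit.
- Retrosynthesis: the nine benzyl ethers; the C3 carbinol of unit 2 (from the 3-ketone); ring C of unit 2 at C4–C4a and O1–C2, giving 5-aryloxyresorcinol 14 and epoxy aldehyde 17; ring C of unit 1 in the same way, giving phenol 10 and epoxy aldehyde 9; last the diaryl ether C–O bond (phenol 4 + aryl bromide 6).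
- Forward: diaryl ether 7, two-carbon homologation and epoxidation, ring C of unit 1 (annulation with 10), release of the resorcinol, ring C of unit 2 (annulation with 17), inversion at C3 of unit 2, global hydrogenolysis.
- Enabling feature: ring A of unit 2 is a phloroglucinol ring in which C4a lies between the O1-bearing C8a and the hydroxylated C5. In 14 this carbon sits between two equivalent hydroxyls, so it is the C-nucleophile for C4; one hydroxyl anchors titanium, the other closes O1–C2, and either assignment gives the same chroman.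
- Stereochemistry: C2 of both units and C3 of unit 1 come from the organocatalytic epoxidations (steps 7 and 12), passed on by inversion at the benzylic epoxide carbon and retention at the other. C3 of unit 2 comes from hydride delivery anti to the 2-aryl group (step 16).

Key step: step 13

**Route**

Step 1
Reactants: 1 3,4,5-trihydroxybenzaldehyde
Product: 2 4-(allyloxy)-3,5-dihydroxybenzaldehyde
Conditions: allyl bromide (1.0 equiv), NaHCO3, NaI (cat.), DMF, 40 °C
Reagents that add atoms: allyl bromide, C=CCBr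
Why: The hydroxyl para to the formyl group is the most acidic, so hydrogen carbonate forms only its phenoxide and the Williamson alkylation should stop at the 4-O-allyl ether.

Step 2
Reactants: 2 4-(allyloxy)-3,5-dihydroxybenzaldehyde
Product: 3 4-(allyloxy)-3,5-bis(benzyloxy)benzaldehyde
Conditions: BnBr (2.3 equiv), K2CO3, DMF, rt
Reagents that add atoms: benzyl bromide, BrCc1ccccc1
Why: Williamson benzylation of the two remaining phenols, with the allyl ether marking O-4 for later release.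

Step 3
Reactants: 3 4-(allyloxy)-3,5-bis(benzyloxy)benzaldehyde
Product: 4 3,5-bis(benzyloxy)-4-hydroxybenzaldehyde
Conditions: Pd(PPh3)4 (2 mol%), K2CO3, MeOH, rt
Reagents that add atoms: none
Why: Zerovalent palladium ionises the aryl allyl ether to a π-allyl complex that methanol captures (Tsuji–Trost deallylation), leaving the benzyl ethers and the aldehyde untouched.

Step 4
Reactants: 5 5-bromoresorcinol
Product: 6 1,3-bis(allyloxy)-5-bromobenzene
Conditions: allyl bromide (2.5 equiv), K2CO3, acetone, reflux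
Reagents that add atoms: allyl bromide, C=CCBr
Why: Double Williamson allylation; the allyl ethers should survive the copper coupling, the epoxidation and the annulation and can be removed beside benzyl ethers.

Step 5
Reactants: 4 3,5-bis(benzyloxy)-4-hydroxybenzaldehyde; 6 1,3-bis(allyloxy)-5-bromobenzene
Product: 7 4-[3,5-bis(allyloxy)phenoxy]-3,5-bis(benzyloxy)benzaldehyde
Conditions: CuI (10 mol%), picolinic acid (20 mol%), K3PO4, DMSO, 90 °C
Reagents that add atoms: none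
Why: Ullmann-type diaryl ether synthesis in which picolinate-ligated monovalent copper couples the 2,6-disubstituted phenoxide of 4 with the unhindered aryl bromide 6.

Step 6
Reactants: 7 4-[3,5-bis(allyloxy)phenoxy]-3,5-bis(benzyloxy)benzaldehyde
Product: 8 (E)-3-{4-[3,5-bis(allyloxy)phenoxy]-3,5-bis(benzyloxy)phenyl}acrylaldehyde
Conditions: Ph3P=CHCHO (1.2 equiv), toluene, 90 °C
Reagents that add atoms: (triphenylphosphoranylidene)acetaldehyde, O=CC=P(c1ccccc1)(c1ccccc1)c1ccccc1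
Why: Wittig olefination with the stabilised formylmethylene ylide should give the E-enal, a two-carbon homologation that brings in C3 and C4 of unit 1.

Step 7
Reactants: 8 (E)-3-{4-[3,5-bis(allyloxy)phenoxy]-3,5-bis(benzyloxy)phenyl}acrylaldehyde
Product: 9 (2R,3S)-3-{4-[3,5-bis(allyloxy)phenoxy]-3,5-bis(benzyloxy)phenyl}oxirane-2-carbaldehyde
Conditions: 35% aq. H2O2 (1.3 equiv), (R)-2-{bis[3,5-bis(trifluoromethyl)phenyl][(trimethylsilyl)oxy]methyl}pyrrolidine (10 mol%), CH2Cl2, rt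
Reagents that add atoms: hydrogen peroxide, OO
Why: The amine forms the (E)-iminium ion of 8, its bulky diaryl(silyloxy)methyl group shields the Si face of C-β so that hydroperoxide adds to the Re face, and the resulting enamine closes the oxirane on the O–O bond, which should give the trans (2R,3S) epoxide (organocatalytic iminium–enamine epoxidation of cinnamaldehydes; the catalyst enantiomer is assigned from this shielding model).

Step 8
Reactants: 9 (2R,3S)-3-{4-[3,5-bis(allyloxy)phenoxy]-3,5-bis(benzyloxy)phenyl}oxirane-2-carbaldehyde; 10 3,5-bis(benzyloxy)phenol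
Product: 12 (2R,3S)-2-{4-[3,5-bis(allyloxy)phenoxy]-3,5-bis(benzyloxy)phenyl}-5,7-bis(benzyloxy)chroman-3-ol, via flavan-3,4-diol 11 (not isolated)
Conditions: 10, Ti(OiPr)4 (1.1 equiv), toluene, rt, iPrOH removed in vacuo; 9, CH2Cl2, −20 to 40 °C until the epoxide is consumed; then Et3SiH, TFA, 0 °C, same flask
Reagents that add atoms: none
Why: Proposed new method: the aryloxytitanium of 10 should add through its ortho carbon to the aldehyde of 9 in a six-membered chelate (C4–C4a), the resulting titanium epoxy-alkoxide should be opened 6-endo at the benzylic epoxide carbon by the aryl oxygen with inversion (O1–C2, C2 R) while C3 keeps the epoxide C–O bond (S), and Et3SiH/TFA then removes the C4 hydroxyl through the benzylic cation; the closest known reaction types are the ortho-specific hydroxyalkylation of titanium and magnesium phenoxides with α-alkoxy aldehydes and with enals (which gives 2H-chromenes), the Ti(OiPr)4-mediated C3-opening of 2,3-epoxy alcohols and the ionic hydrogenation of flavan-4-ols.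

Step 9
Reactants: 12 (2R,3S)-2-{4-[3,5-bis(allyloxy)phenoxy]-3,5-bis(benzyloxy)phenyl}-5,7-bis(benzyloxy)chroman-3-ol
Product: 13 (2R,3S)-2-{4-[3,5-bis(allyloxy)phenoxy]-3,5-bis(benzyloxy)phenyl}-3,5,7-tris(benzyloxy)chromane
Conditions: NaH, BnBr, DMF, 0 °C to rt
Reagents that add atoms: benzyl bromide, BrCc1ccccc1
Why: Williamson benzylation of the only free hydroxyl distinguishes the C3 hydroxyl of unit 1 from the C3 hydroxyl of unit 2 that is oxidised later.

Step 10
Reactants: 13 (2R,3S)-2-{4-[3,5-bis(allyloxy)phenoxy]-3,5-bis(benzyloxy)phenyl}-3,5,7-tris(benzyloxy)chromane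
Product: 14 5-{2,6-bis(benzyloxy)-4-[(2R,3S)-3,5,7-tris(benzyloxy)chroman-2-yl]phenoxy}benzene-1,3-diol
Conditions: Pd(PPh3)4 (5 mol%), K2CO3, MeOH/THF, rt
Reagents that add atoms: none
Why: Tsuji–Trost deallylation as in step 3 should free the two resorcinol hydroxyls while the five benzyl ethers stay.

Step 11
Reactants: 15 3,4,5-tris(benzyloxy)benzaldehyde
Product: 16 (E)-3-[3,4,5-tris(benzyloxy)phenyl]acrylaldehyde
Conditions: Ph3P=CHCHO (1.2 equiv), toluene, 90 °C
Reagents that add atoms: (triphenylphosphoranylidene)acetaldehyde, O=CC=P(c1ccccc1)(c1ccccc1)c1ccccc1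
Why: Wittig olefination with the stabilised ylide should give the E-enal that carries C2, C3 and C4 of unit 2.

Step 12
Reactants: 16 (E)-3-[3,4,5-tris(benzyloxy)phenyl]acrylaldehyde
Product: 17 (2R,3S)-3-[3,4,5-tris(benzyloxy)phenyl]oxirane-2-carbaldehyde
Conditions: 35% aq. H2O2 (1.3 equiv), (R)-2-{bis[3,5-bis(trifluoromethyl)phenyl][(trimethylsilyl)oxy]methyl}pyrrolidine (10 mol%), CH2Cl2, rt
Reagents that add atoms: hydrogen peroxide, OO
Why: Same iminium–enamine epoxidation as in step 7, with hydroperoxide adding to the Re face of C-β and ring closure giving the trans (2R,3S) epoxy aldehyde.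

Step 13
Reactants: 14 5-{2,6-bis(benzyloxy)-4-[(2R,3S)-3,5,7-tris(benzyloxy)chroman-2-yl]phenoxy}benzene-1,3-diol; 17 (2R,3S)-3-[3,4,5-tris(benzyloxy)phenyl]oxirane-2-carbaldehyde
Product: 19 (2R,3S)-7-{2,6-bis(benzyloxy)-4-[(2R,3S)-3,5,7-tris(benzyloxy)chroman-2-yl]phenoxy}-2-[3,4,5-tris(benzyloxy)phenyl]chromane-3,5-diol, via dimeric flavan-3,4-diol 18 (not isolated)
Conditions: 14, Ti(OiPr)4 (2.2 equiv), toluene, rt, iPrOH removed in vacuo; 17 (1.1 equiv), CH2Cl2, −20 to 40 °C until the epoxide is consumed; then Et3SiH, TFA, 0 °C, same flask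
Reagents that add atoms: none
Why: Proposed new method: the titanium aryloxide of 14 should add through the carbon between its two oxygens to the aldehyde of 17 in a six-membered chelate (C4–C4a bond), and the titanium epoxy-alkoxide so formed should be opened at the benzylic epoxide carbon by the second ring oxygen (O1–C2 bond), after which Et3SiH/TFA removes the C4 hydroxyl by ionic hydrogenation. The closest known reaction types are the ortho-specific hydroxyalkylation of titanium and magnesium phenoxides with α-alkoxy aldehydes and with enals (the latter giving 2H-chromenes), the Ti(OiPr)4-mediated opening of 2,3-epoxy alcohols at C3, and the acid-catalysed cyclisation of 2-(2,3-epoxy-3-arylpropyl)phenols to trans-flavan-3-ols. Ring C closes by a 6-endo-tet opening of the epoxide, favoured over 5-exo by the benzylic position and by chelation of titanium between the C4 alkoxide and the epoxide oxygen, so the whole is a formal [3+3] annulation of a C,O-bisnucleophile with a three-carbon bis-electrophile. C2 arises with inversion at the benzylic epoxide carbon of 17 (S to R) and C3 keeps its epoxide C–O bond (retention, S), so the epoxidation of step 12 controls both centres and the ring is 2,3-trans; the transient C4 carbinol centre is erased by the reduction. The step needs chemoselectivity for the resorcinol over the benzylated ring A of unit 1, secured because only a free phenol binds titanium, and regioselectivity for the carbon flanked by both hydroxyls, secured by double ortho-activation and by the bulky 2,6-bis(benzyloxy)aryloxy group that screens the two other ring carbons. Because the two hydroxyls of 14 are equivalent, it does not matter which one holds titanium and which one becomes O1.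

Step 14
Reactants: 19 (2R,3S)-7-{2,6-bis(benzyloxy)-4-[(2R,3S)-3,5,7-tris(benzyloxy)chroman-2-yl]phenoxy}-2-[3,4,5-tris(benzyloxy)phenyl]chromane-3,5-diol
Product: 20 (2R,3S)-5-(benzyloxy)-7-{2,6-bis(benzyloxy)-4-[(2R,3S)-3,5,7-tris(benzyloxy)chroman-2-yl]phenoxy}-2-[3,4,5-tris(benzyloxy)phenyl]chroman-3-ol
Conditions: BnBr (1.1 equiv), K2CO3, DMF, rt
Reagents that add atoms: benzyl bromide, BrCc1ccccc1
Why: Carbonate deprotonates only the phenol, so the Williamson benzylation should leave the secondary C3 hydroxyl free for oxidation.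

Step 15
Reactants: 20 (2R,3S)-5-(benzyloxy)-7-{2,6-bis(benzyloxy)-4-[(2R,3S)-3,5,7-tris(benzyloxy)chroman-2-yl]phenoxy}-2-[3,4,5-tris(benzyloxy)phenyl]chroman-3-ol
Product: 21 (2R)-5-(benzyloxy)-7-{2,6-bis(benzyloxy)-4-[(2R,3S)-3,5,7-tris(benzyloxy)chroman-2-yl]phenoxy}-2-[3,4,5-tris(benzyloxy)phenyl]chroman-3-one
Conditions: Dess–Martin periodinane, CH2Cl2, rt
Reagents that add atoms: none
Why: Dess–Martin oxidation of the single free secondary alcohol under near-neutral conditions should give the flavan-3-one without enolisation at C2, as is usual for benzylated gallocatechins.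

Step 16
Reactants: 21 (2R)-5-(benzyloxy)-7-{2,6-bis(benzyloxy)-4-[(2R,3S)-3,5,7-tris(benzyloxy)chroman-2-yl]phenoxy}-2-[3,4,5-tris(benzyloxy)phenyl]chroman-3-one
Product: 22 (2R,3R)-5-(benzyloxy)-7-{2,6-bis(benzyloxy)-4-[(2R,3S)-3,5,7-tris(benzyloxy)chroman-2-yl]phenoxy}-2-[3,4,5-tris(benzyloxy)phenyl]chroman-3-ol
Conditions: LiBH(s-Bu)3 (L-Selectride), THF, −78 °C
Reagents that add atoms: none
Why: The bulky hydride attacks the C3 carbonyl from the face opposite the 2-aryl group, which should give the axial, 2,3-cis (3R) alcohol (substrate-controlled reduction of flavan-3-ones).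

Step 17
Reactants: 22 (2R,3R)-5-(benzyloxy)-7-{2,6-bis(benzyloxy)-4-[(2R,3S)-3,5,7-tris(benzyloxy)chroman-2-yl]phenoxy}-2-[3,4,5-tris(benzyloxy)phenyl]chroman-3-ol
Product: 23 (2R,3R)-7-{2,6-dihydroxy-4-[(2R,3S)-3,5,7-trihydroxychroman-2-yl]phenoxy}-2-(3,4,5-trihydroxyphenyl)chromane-3,5-diol
Conditions: H2 (1 atm), Pd(OH)2/C, THF/MeOH, rt
Reagents that add atoms: none
Why: Hydrogenolysis of all nine benzyl ethers over Pd(OH)2/C in a neutral solvent should free the polyphenol without opening the benzylic C2–O1 bonds or epimerising C2.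

**Compound list**

1 | 3,4,5-trihydroxybenzaldehyde | O=Cc1cc(O)c(O)c(O)c1 | starting material
2 | 4-(allyloxy)-3,5-dihydroxybenzaldehyde | O=Cc1cc(O)c(OCC=C)c(O)c1 | intermediate
3 | 4-(allyloxy)-3,5-bis(benzyloxy)benzaldehyde | O=Cc1cc(OCc2ccccc2)c(OCC=C)c(OCc2ccccc2)c1 | intermediate
4 | 3,5-bis(benzyloxy)-4-hydroxybenzaldehyde | O=Cc1cc(OCc2ccccc2)c(O)c(OCc2ccccc2)c1 | intermediate
5 | 5-bromoresorcinol (5-bromobenzene-1,3-diol) | Oc1cc(O)cc(Br)c1 | starting material
6 | 1,3-bis(allyloxy)-5-bromobenzene | C=CCOc1cc(Br)cc(OCC=C)c1 | intermediate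
7 | 4-[3,5-bis(allyloxy)phenoxy]-3,5-bis(benzyloxy)benzaldehyde | O=Cc1cc(OCc2ccccc2)c(Oc2cc(OCC=C)cc(OCC=C)c2)c(OCc2ccccc2)c1 | intermediate
8 | (E)-3-{4-[3,5-bis(allyloxy)phenoxy]-3,5-bis(benzyloxy)phenyl}acrylaldehyde | O=C/C=C/c1cc(OCc2ccccc2)c(Oc2cc(OCC=C)cc(OCC=C)c2)c(OCc2ccccc2)c1 | intermediate
9 | (2R,3S)-3-{4-[3,5-bis(allyloxy)phenoxy]-3,5-bis(benzyloxy)phenyl}oxirane-2-carbaldehyde (trans) | O=C[C@@H]1O[C@H]1c1cc(OCc2ccccc2)c(Oc2cc(OCC=C)cc(OCC=C)c2)c(OCc2ccccc2)c1 | intermediate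
10 | 3,5-bis(benzyloxy)phenol | Oc1cc(OCc2ccccc2)cc(OCc2ccccc2)c1 | starting material
11 | (2R,3S)-2-{4-[3,5-bis(allyloxy)phenoxy]-3,5-bis(benzyloxy)phenyl}-5,7-bis(benzyloxy)chromane-3,4-diol (either C4 epimer) | O(Cc1ccccc1)c1cc(OCc2ccccc2)c3c(c1)O[C@H](c1cc(OCc2ccccc2)c(Oc2cc(OCC=C)cc(OCC=C)c2)c(OCc2ccccc2)c1)[C@@H](O)C3O | intermediate
12 | (2R,3S)-2-{4-[3,5-bis(allyloxy)phenoxy]-3,5-bis(benzyloxy)phenyl}-5,7-bis(benzyloxy)chroman-3-ol | O(Cc1ccccc1)c1cc(OCc2ccccc2)c3c(c1)O[C@H](c1cc(OCc2ccccc2)c(Oc2cc(OCC=C)cc(OCC=C)c2)c(OCc2ccccc2)c1)[C@@H](O)C3 | intermediate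
13 | (2R,3S)-2-{4-[3,5-bis(allyloxy)phenoxy]-3,5-bis(benzyloxy)phenyl}-3,5,7-tris(benzyloxy)chromane | O(Cc1ccccc1)c1cc(OCc2ccccc2)c3c(c1)O[C@H](c1cc(OCc2ccccc2)c(Oc2cc(OCC=C)cc(OCC=C)c2)c(OCc2ccccc2)c1)[C@@H](OCc1ccccc1)C3 | intermediate
14 | 5-{2,6-bis(benzyloxy)-4-[(2R,3S)-3,5,7-tris(benzyloxy)chroman-2-yl]phenoxy}benzene-1,3-diol | O(Cc1ccccc1)c1cc(OCc2ccccc2)c3c(c1)O[C@H](c1cc(OCc2ccccc2)c(Oc2cc(O)cc(O)c2)c(OCc2ccccc2)c1)[C@@H](OCc1ccccc1)C3 | intermediate
15 | 3,4,5-tris(benzyloxy)benzaldehyde | O=Cc1cc(OCc2ccccc2)c(OCc2ccccc2)c(OCc2ccccc2)c1 | starting material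
16 | (E)-3-[3,4,5-tris(benzyloxy)phenyl]acrylaldehyde | O=C/C=C/c1cc(OCc2ccccc2)c(OCc2ccccc2)c(OCc2ccccc2)c1 | intermediate
17 | (2R,3S)-3-[3,4,5-tris(benzyloxy)phenyl]oxirane-2-carbaldehyde (trans) | O=C[C@@H]1O[C@H]1c1cc(OCc2ccccc2)c(OCc2ccccc2)c(OCc2ccccc2)c1 | intermediate
18 | (2R,3S)-7-{2,6-bis(benzyloxy)-4-[(2R,3S)-3,5,7-tris(benzyloxy)chroman-2-yl]phenoxy}-2-[3,4,5-tris(benzyloxy)phenyl]chromane-3,4,5-triol (either C4 epimer) | O(Cc5ccccc5)c1cc(OCc5ccccc5)c2c(c1)O[C@H](c1cc(OCc5ccccc5)c(Oc3cc(O)c4c(c3)O[C@H](c3cc(OCc5ccccc5)c(OCc5ccccc5)c(OCc5ccccc5)c3)[C@@H](O)C4O)c(OCc5ccccc5)c1)[C@@H](OCc5ccccc5)C2 | intermediate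
19 | (2R,3S)-7-{2,6-bis(benzyloxy)-4-[(2R,3S)-3,5,7-tris(benzyloxy)chroman-2-yl]phenoxy}-2-[3,4,5-tris(benzyloxy)phenyl]chromane-3,5-diol | O(Cc5ccccc5)c1cc(OCc5ccccc5)c2c(c1)O[C@H](c1cc(OCc5ccccc5)c(Oc3cc(O)c4c(c3)O[C@H](c3cc(OCc5ccccc5)c(OCc5ccccc5)c(OCc5ccccc5)c3)[C@@H](O)C4)c(OCc5ccccc5)c1)[C@@H](OCc5ccccc5)C2 | intermediate
20 | (2R,3S)-5-(benzyloxy)-7-{2,6-bis(benzyloxy)-4-[(2R,3S)-3,5,7-tris(benzyloxy)chroman-2-yl]phenoxy}-2-[3,4,5-tris(benzyloxy)phenyl]chroman-3-ol | O(Cc5ccccc5)c1cc(OCc5ccccc5)c2c(c1)O[C@H](c1cc(OCc5ccccc5)c(Oc3cc(OCc5ccccc5)c4c(c3)O[C@H](c3cc(OCc5ccccc5)c(OCc5ccccc5)c(OCc5ccccc5)c3)[C@@H](O)C4)c(OCc5ccccc5)c1)[C@@H](OCc5ccccc5)C2 | intermediate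
21 | (2R)-5-(benzyloxy)-7-{2,6-bis(benzyloxy)-4-[(2R,3S)-3,5,7-tris(benzyloxy)chroman-2-yl]phenoxy}-2-[3,4,5-tris(benzyloxy)phenyl]chroman-3-one | O(Cc5ccccc5)c1cc(OCc5ccccc5)c2c(c1)O[C@H](c1cc(OCc5ccccc5)c(Oc3cc(OCc5ccccc5)c4c(c3)O[C@H](c3cc(OCc5ccccc5)c(OCc5ccccc5)c(OCc5ccccc5)c3)C(=O)C4)c(OCc5ccccc5)c1)[C@@H](OCc5ccccc5)C2 | intermediate
22 | (2R,3R)-5-(benzyloxy)-7-{2,6-bis(benzyloxy)-4-[(2R,3S)-3,5,7-tris(benzyloxy)chroman-2-yl]phenoxy}-2-[3,4,5-tris(benzyloxy)phenyl]chroman-3-ol | O(Cc5ccccc5)c1cc(OCc5ccccc5)c2c(c1)O[C@H](c1cc(OCc5ccccc5)c(Oc3cc(OCc5ccccc5)c4c(c3)O[C@H](c3cc(OCc5ccccc5)c(OCc5ccccc5)c(OCc5ccccc5)c3)[C@H](O)C4)c(OCc5ccccc5)c1)[C@@H](OCc5ccccc5)C2 | intermediate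
23 | (2R,3R)-7-{2,6-dihydroxy-4-[(2R,3S)-3,5,7-trihydroxychroman-2-yl]phenoxy}-2-(3,4,5-trihydroxyphenyl)chromane-3,5-diol (CNP0298095.1) | Oc1cc(O)c2c(c1)O[C@H](c1cc(O)c(Oc3cc(O)c4c(c3)O[C@H](c3cc(O)c(O)c(O)c3)[C@H](O)C4)c(O)c1)[C@@H](O)C2 | target

**Step count and risks**

Total steps: 17. Longest linear sequence: 14 (steps 1–3, 5–10, 13–17).

Steps most likely to fail:

1. Step 13 (Proposed new method). What may go wrong: C–C bond formation at a ring carbon next to the aryloxy group instead of between the two hydroxyls; 5-exo instead of 6-endo opening of the epoxide; Lewis-acid rearrangement of the epoxy aldehyde before it is captured. The fallback uses known reactions only, sets out from 14 and 17 and comes back at 19. Epoxy aldehyde 17 is reduced (NaBH4, MeOH, 0 °C) to the epoxy alcohol [(2S,3S)-3-[3,4,5-tris(benzyloxy)phenyl]oxiran-2-yl]methanol F1. One phenoxide of 14 (NaOH, aqueous dioxane, 70 °C, 14 in excess and recovered) opens F1 at the benzylic carbon with inversion to give the aryl ether diol (2S,3R)-3-(3-hydroxy-5-{2,6-bis(benzyloxy)-4-[(2R,3S)-3,5,7-tris(benzyloxy)chroman-2-yl]phenoxy}phenoxy)-3-[3,4,5-tris(benzyloxy)phenyl]propane-1,2-diol F2. Mitsunobu cyclodehydration of the 1,2-diol (PPh3, DIAD, toluene) closes the terminal epoxide 3-{2,6-bis(benzyloxy)-4-[(2R,3S)-3,5,7-tris(benzyloxy)chroman-2-yl]phenoxy}-5-{(R)-[(S)-oxiran-2-yl][3,4,5-tris(benzyloxy)phenyl]methoxy}phenol F3. Intramolecular Friedel–Crafts epoxy–arene cyclisation in HFIP at room temperature (6-endo attack of the ring carbon between the two oxygens on the terminal epoxide carbon) should then give 19.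

2. Step 8 (Proposed new method). What may go wrong: rearrangement or 5-exo opening of the epoxide, or ionisation at the benzylic C2–O1 bond in the acidic reduction stage with loss of configuration. The fallback sets out from 9 and 10 and comes back at 12. Reduction of 9 (NaBH4, MeOH, 0 °C) gives the epoxy alcohol [(2S,3S)-3-{4-[3,5-bis(allyloxy)phenoxy]-3,5-bis(benzyloxy)phenyl}oxiran-2-yl]methanol F4. The sodium phenoxide of 10 (NaOH, aqueous dioxane, 70 °C) opens F4 at the benzylic carbon with inversion to the diol (2S,3R)-3-[3,5-bis(benzyloxy)phenoxy]-3-{4-[3,5-bis(allyloxy)phenoxy]-3,5-bis(benzyloxy)phenyl}propane-1,2-diol F5. Mitsunobu cyclodehydration (PPh3, DIAD, toluene) gives the terminal epoxide (S)-2-{(R)-[3,5-bis(benzyloxy)phenoxy]{4-[3,5-bis(allyloxy)phenoxy]-3,5-bis(benzyloxy)phenyl}methyl}oxirane F6. Epoxy–arene cyclisation in HFIP (6-endo, the two ortho carbons being equivalent) should give 12.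

3. Step 5. What may go wrong: slow C–O bond formation at the hindered, formyl-deactivated 2,6-dialkoxyphenoxide, with competing protodebromination of 6 at the temperature needed. The fallback sets out from 4 and 6 and comes back at 7. Bromide 6 is converted (n-BuLi, THF, −78 °C; B(OiPr)3; aqueous HCl) into [3,5-bis(allyloxy)phenyl]boronic acid F7. F7 is joined to 4 by Chan–Lam coupling (Cu(OAc)2, pyridine, 4 Å molecular sieves, air, CH2Cl2, rt), an oxidative coupling at divalent copper that runs at room temperature and is known to accept ortho,ortho-disubstituted phenols.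

**Further compounds**

F1 | step 13 | [(2S,3S)-3-[3,4,5-tris(benzyloxy)phenyl]oxiran-2-yl]methanol | OC[C@@H]1O[C@H]1c1cc(OCc2ccccc2)c(OCc2ccccc2)c(OCc2ccccc2)c1
F2 | step 13 | (2S,3R)-3-(3-hydroxy-5-{2,6-bis(benzyloxy)-4-[(2R,3S)-3,5,7-tris(benzyloxy)chroman-2-yl]phenoxy}phenoxy)-3-[3,4,5-tris(benzyloxy)phenyl]propane-1,2-diol | O(Cc5ccccc5)c1cc(OCc5ccccc5)c2c(c1)O[C@H](c1cc(OCc5ccccc5)c(Oc3cc(O)cc(O[C@H](c4cc(OCc5ccccc5)c(OCc5ccccc5)c(OCc5ccccc5)c4)[C@@H](O)CO)c3)c(OCc5ccccc5)c1)[C@@H](OCc5ccccc5)C2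
F3 | step 13 | 3-{2,6-bis(benzyloxy)-4-[(2R,3S)-3,5,7-tris(benzyloxy)chroman-2-yl]phenoxy}-5-{(R)-[(S)-oxiran-2-yl][3,4,5-tris(benzyloxy)phenyl]methoxy}phenol | O(Cc5ccccc5)c1cc(OCc5ccccc5)c2c(c1)O[C@H](c1cc(OCc5ccccc5)c(Oc3cc(O)cc(O[C@H](c4cc(OCc5ccccc5)c(OCc5ccccc5)c(OCc5ccccc5)c4)[C@@H]6CO6)c3)c(OCc5ccccc5)c1)[C@@H](OCc5ccccc5)C2
F4 | step 8 | [(2S,3S)-3-{4-[3,5-bis(allyloxy)phenoxy]-3,5-bis(benzyloxy)phenyl}oxiran-2-yl]methanol | OC[C@@H]1O[C@H]1c1cc(OCc2ccccc2)c(Oc2cc(OCC=C)cc(OCC=C)c2)c(OCc2ccccc2)c1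
F5 | step 8 | (2S,3R)-3-[3,5-bis(benzyloxy)phenoxy]-3-{4-[3,5-bis(allyloxy)phenoxy]-3,5-bis(benzyloxy)phenyl}propane-1,2-diol | O(Cc1ccccc1)c1cc(OCc2ccccc2)cc(O[C@H](c2cc(OCc3ccccc3)c(Oc3cc(OCC=C)cc(OCC=C)c3)c(OCc3ccccc3)c2)[C@@H](O)CO)c1
F6 | step 8 | (S)-2-{(R)-[3,5-bis(benzyloxy)phenoxy]{4-[3,5-bis(allyloxy)phenoxy]-3,5-bis(benzyloxy)phenyl}methyl}oxirane | O(Cc1ccccc1)c1cc(OCc2ccccc2)cc(O[C@H](c2cc(OCc3ccccc3)c(Oc3cc(OCC=C)cc(OCC=C)c3)c(OCc3ccccc3)c2)[C@@H]4CO4)c1
F7 | step 5 | [3,5-bis(allyloxy)phenyl]boronic acid | OB(O)c1cc(OCC=C)cc(OCC=C)c1
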